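**Retrosynthetic overview**
1. The C‑6 hydroxyl and the 7,8‑epoxide go on last, from a C‑6/C‑7 alkene by ene oxygenation and Ti‑mediated oxygen transfer.
2. The C‑4–C‑5 bond comes from an intramolecular aldol of the C‑9 ketone onto a C‑4 aldehyde, which closes the second six‑membered ring.
3. The C‑1–C‑8 bond (key step) comes from an α‑ketol 1,2‑shift that expands a 1‑acylcyclopent‑3‑en‑1‑ol to a 2‑hydroxycyclohex‑4‑enone and creates C‑1.
4. The ketol comes from alkynyl addition to a five‑membered ketone and CO2‑mediated hydration; N and C‑3 come from an Ellman alkynylation, the C10 acid from a B‑alkyl Suzuki coupling.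
5. Ring order: cyclopentene (bought) → cyclohexenone (ring expansion) → bicyclo[3.3.1]nonane (aldol) → epoxide.

**Assumptions and conventions**
- Compound numbers start at Step 1, in order of first appearance.
- Positions: C‑1 bridgehead C–OH, C‑2 CH2, C‑3 CHN, C‑4 CHOH, C‑5 bridgehead CH, C‑6 CHOH, C‑7/C‑8 epoxide, C‑9 C=O.
- Cyclopent‑3‑en‑1‑one, ethyl (E)‑3‑iodoacrylate, 60 % aq. 2,2‑dimethoxyacetaldehyde, tert‑butanesulfinamide and ethynylmagnesium bromide are taken as bought.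
- The Ellman addition in Step 3 is taken to follow the usual cyclic Mg‑chelate model; the enantiomer of the sulfinamide that gives the (S)‑amine is used.
- The ligand in Step 7 is used as the enantiomer that delivers the drawn configuration.

**Step 1**
Reactants: 1 hept‑1‑ene; 2 ethyl (2E)‑3‑iodoprop‑2‑enoate
Product: 5 (2E)‑dec‑2‑enoic acid, via 9‑heptyl‑9‑borabicyclo[3.3.1]nonane 3 (not isolated), via ethyl (2E)‑dec‑2‑enoate 4 (not isolated)
Conditions: 9‑BBN, THF, 0 °C→rt; then 2, PdCl2(dppf) (3 mol%), aq. K3PO4, DMF, rt; then LiOH, H2O–MeOH, 40 °C; HCl work‑up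
Reagents that add atoms: lithium hydroxide, [Li+].[OH-]
Why: Anti‑Markovnikov hydroboration and B‑alkyl Suzuki–Miyaura coupling proceed with retention of the (E)‑vinyl iodide geometry, and saponification in the same pot gives the (E)‑C10 acid.

**Step 2**
Reactants: 6 2,2‑dimethoxyacetaldehyde; 7 2‑methylpropane‑2‑sulfinamide (enantiomer as required for 10)
Product: 8 (E)‑N‑(2,2‑dimethoxyethylidene)‑2‑methylpropane‑2‑sulfinamide
Conditions: CuSO4 (anhydrous, excess), CH2Cl2, rt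
Reagents that add atoms: none
Why: Ellman condensation under dehydrating conditions gives the (E)‑N‑sulfinyl aldimine; no stereocentre is formed.

**Step 3**
Reactants: 8 (E)‑N‑(2,2‑dimethoxyethylidene)‑2‑methylpropane‑2‑sulfinamide; 9 ethynylmagnesium bromide
Product: 10 N‑[(2S)‑1,1‑dimethoxybut‑3‑yn‑2‑yl]‑2‑methylpropane‑2‑sulfinamide
Conditions: CH2Cl2, −78→−40 °C; aq. work‑up
Reagents that add atoms: none
Why: With the appropriate enantiomer of the auxiliary, Ellman alkynylation through the six‑membered Mg–O=S chelate with tert‑butyl equatorial directs the alkynyl group to the Si face of the C=N bond, setting the future C‑3 as (S).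

**Step 4**
Reactants: 10 N‑[(2S)‑1,1‑dimethoxybut‑3‑yn‑2‑yl]‑2‑methylpropane‑2‑sulfinamide; 5 (2E)‑dec‑2‑enoic acid
Product: 12 (2E)‑N‑[(2S)‑1,1‑dimethoxybut‑3‑yn‑2‑yl]dec‑2‑enamide, via (2S)‑1,1‑dimethoxybut‑3‑yn‑2‑aminium chloride 11 (not isolated)
Conditions: HCl (4 M in dioxane), MeOH, 0 °C→rt; evaporate; then 5, EDC·HCl, HOBt, i‑Pr2NEt, CH2Cl2, 0 °C→rt
Reagents that add atoms: none
Why: Acidic methanolysis cleaves only the S–N bond (acetal and alkyne survive), and carbodiimide/HOBt amide coupling of the crude ammonium salt installs the side chain without touching the stereocentre.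

**Step 5**
Reactants: 12 (2E)‑N‑[(2S)‑1,1‑dimethoxybut‑3‑yn‑2‑yl]dec‑2‑enamide; 13 cyclopent‑3‑en‑1‑one
Product: 14 (2E)‑N‑[(2S)‑4‑(1‑hydroxycyclopent‑3‑en‑1‑yl)‑1,1‑dimethoxybut‑3‑yn‑2‑yl]dec‑2‑enamide
Conditions: i‑PrMgCl·LiCl (2.1 equiv), THF, 0 °C→rt; LaCl3·2LiCl (1.1 equiv); then 13, 0 °C; aq. work‑up
Reagents that add atoms: none
Why: The turbo‑Grignard deprotonates N–H and the terminal alkyne, and lanthanide‑promoted 1,2‑addition of the weakly basic alkynyl metal outruns enolisation of the ketone; the carbinol carbon is not stereogenic because the ring is symmetric.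

**Step 6**
Reactants: 14 (2E)‑N‑[(2S)‑4‑(1‑hydroxycyclopent‑3‑en‑1‑yl)‑1,1‑dimethoxybut‑3‑yn‑2‑yl]dec‑2‑enamide
Product: 16 (2E)‑N‑[(2S)‑4‑(1‑hydroxycyclopent‑3‑en‑1‑yl)‑1,1‑dimethoxy‑4‑oxobutan‑2‑yl]dec‑2‑enamide, via (2E)‑N‑[(2S,3Z)‑1,1‑dimethoxy‑3‑(2‑oxo‑1,3‑dioxaspiro[4.4]non‑7‑en‑4‑ylidene)propan‑2‑yl]dec‑2‑enamide 15 (not isolated)
Conditions: AgOAc (10 mol%), DBU (1 equiv), CO2 (10 bar), MeCN, rt; then K2CO3, H2O–MeOH, rt
Reagents that add atoms: carbon dioxide, O=C=O (supplies the ketone oxygen; its carbon leaves again); water, O (net H2O is added)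
Why: In the silver‑catalysed carboxylative cyclisation the alkoxide–CO2 adduct attacks the activated alkyne 5‑exo‑dig, so oxygen goes only to the alkyne carbon next to the carbinol, and hydrolysis of the enol carbonate gives the α‑hydroxy ketone (CO2‑mediated hydration) without Meyer–Schuster rearrangement.

**Step 7 (key step)**
Reactants: 16 (2E)‑N‑[(2S)‑4‑(1‑hydroxycyclopent‑3‑en‑1‑yl)‑1,1‑dimethoxy‑4‑oxobutan‑2‑yl]dec‑2‑enamide
Product: 17 (2E)‑N‑[(2S)‑3‑[(1R)‑1‑hydroxy‑2‑oxocyclohex‑4‑en‑1‑yl]‑1,1‑dimethoxypropan‑2‑yl]dec‑2‑enamide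
Conditions: [Cu(t‑Bu‑box)](SbF6)2 (15 mol%, the enantiomer that furnishes 17), 4 Å MS, (CH2Cl)2, 40 °C
Reagents that add atoms: none
Why: Proposed new method: a Cu(II)–bisoxazoline‑catalysed, diastereotopic‑group‑selective α‑ketol ring expansion, in which the hydroxyl and carbonyl oxygens of 16 chelate square‑planar Cu(II), the two allylic ring CH2 groups on the carbinol carbon sit above and below the chelate plane, the C2‑symmetric ligand blocks one, and the other makes the suprafacial 1,2‑shift to the activated carbonyl carbon (five‑ to six‑membered ring, acyclic to ring ketone), creating the quaternary carbinol (R) that becomes C‑1; the closest known reaction type is the Lewis‑acid α‑ketol (acyloin) ring expansion of 1‑acylcycloalkanols and its Ni‑ or Cu‑catalysed enantioselective variants on aryl or 1,2‑dicarbonyl ketols, not yet shown for an aliphatic, amide‑bearing 1‑acylcyclopent‑3‑en‑1‑ol.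

**Step 8**
Reactants: 17 (2E)‑N‑[(2S)‑3‑[(1R)‑1‑hydroxy‑2‑oxocyclohex‑4‑en‑1‑yl]‑1,1‑dimethoxypropan‑2‑yl]dec‑2‑enamide
Product: 20 (2E)‑N‑[(1R,3S,4R,5R)‑1,4‑dihydroxy‑9‑oxobicyclo[3.3.1]non‑6‑en‑3‑yl]dec‑2‑enamide, via (2E)‑N‑[(2S)‑1‑[(1R)‑1‑hydroxy‑2‑oxocyclohex‑4‑en‑1‑yl]‑3‑oxopropan‑2‑yl]dec‑2‑enamide 18 (not isolated), via (2E)‑N‑[(3S,5R)‑2‑hydroxy‑6‑oxo‑1‑oxaspiro[4.5]dec‑8‑en‑3‑yl]dec‑2‑enamide 19 (not isolated)
Conditions: TFA–H2O (4:1), 0 °C; evaporate; then MgBr2·OEt2 (3 equiv), i‑Pr2NEt (4 equiv), CH2Cl2, 0 °C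
Reagents that add atoms: water, O
Why: Acetal hydrolysis frees the aldehyde (resting as its spiro‑hemiacetal), and soft enolisation gives a Mg dienolate that adds through its α‑carbon in a chelated six‑membered transition state (intramolecular aldol); the bridge can only close cis so C‑5 follows C‑1, Mg chelation puts the new C‑4 hydroxyl exo and cis to the amide, and dehydration is blocked by Bredt's rule.

**Step 9**
Reactants: 20 (2E)‑N‑[(1R,3S,4R,5R)‑1,4‑dihydroxy‑9‑oxobicyclo[3.3.1]non‑6‑en‑3‑yl]dec‑2‑enamide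
Product: 22 (2E)‑N‑[(1S,3S,4R,5S,6S,7S,8S)‑7,8‑epoxy‑1,4,6‑trihydroxy‑9‑oxobicyclo[3.3.1]nonan‑3‑yl]dec‑2‑enamide, via (2E)‑N‑[(1S,3S,4R,5S,6R)‑6‑hydroperoxy‑1,4‑dihydroxy‑9‑oxobicyclo[3.3.1]non‑7‑en‑3‑yl]dec‑2‑enamide 21 (not isolated)
Conditions: O2, TPP (1 mol%), hν (visible), CH2Cl2, −10 °C; then Ti(Oi‑Pr)4 (0.5 equiv), 4 Å MS, −20→0 °C
Reagents that add atoms: dioxygen, O=O
Why: In the Schenck ene reaction singlet oxygen attacks C‑6 on the open exo face and removes the axial exo H‑8 (H‑5 is at the bridgehead and unavailable), giving the 6‑exo‑hydroperoxide with the alkene moved to C‑7/C‑8, and Ti(IV)‑mediated oxygen transfer then epoxidises that alkene syn to the C‑6 oxygen, setting C‑6, C‑7 and C‑8.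

**Compound list**
1 | hept‑1‑ene | C=CCCCCC | starting material
2 | ethyl (2E)‑3‑iodoprop‑2‑enoate | CCOC(=O)/C=C/I | starting material
3 | 9‑heptyl‑9‑borabicyclo[3.3.1]nonane | CCCCCCCB1C2CCCC1CCC2 | intermediate
4 | ethyl (2E)‑dec‑2‑enoate | CCCCCCC/C=C/C(=O)OCC | intermediate
5 | (2E)‑dec‑2‑enoic acid | CCCCCCC/C=C/C(=O)O | intermediate
6 | 2,2‑dimethoxyacetaldehyde | COC(OC)C=O | starting material
7 | 2‑methylpropane‑2‑sulfinamide (one enantiomer; the structures of 7, 8 and 10 do not show its hand) | CC(C)(C)S(=O)N | starting material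
8 | (E)‑N‑(2,2‑dimethoxyethylidene)‑2‑methylpropane‑2‑sulfinamide | CC(C)(C)S(=O)/N=C/C(OC)OC | intermediate
9 | ethynylmagnesium bromide | C#C[Mg]Br | starting material
10 | N‑[(2S)‑1,1‑dimethoxybut‑3‑yn‑2‑yl]‑2‑methylpropane‑2‑sulfinamide | CC(C)(C)S(=O)N[C@@H](C#C)C(OC)OC | intermediate
11 | (2S)‑1,1‑dimethoxybut‑3‑yn‑2‑aminium chloride | [NH3+][C@@H](C#C)C(OC)OC.[Cl-] | intermediate
12 | (2E)‑N‑[(2S)‑1,1‑dimethoxybut‑3‑yn‑2‑yl]dec‑2‑enamide | CCCCCCC/C=C/C(=O)N[C@@H](C#C)C(OC)OC | intermediate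
13 | cyclopent‑3‑en‑1‑one | O=C1CC=CC1 | starting material
14 | (2E)‑N‑[(2S)‑4‑(1‑hydroxycyclopent‑3‑en‑1‑yl)‑1,1‑dimethoxybut‑3‑yn‑2‑yl]dec‑2‑enamide | CCCCCCC/C=C/C(=O)N[C@@H](C#CC1(O)CC=CC1)C(OC)OC | intermediate
15 | (2E)‑N‑[(2S,3Z)‑1,1‑dimethoxy‑3‑(2‑oxo‑1,3‑dioxaspiro[4.4]non‑7‑en‑4‑ylidene)propan‑2‑yl]dec‑2‑enamide | O=C1O/C(=C\[C@H](NC(=O)/C=C/CCCCCCC)C(OC)OC)C2(CC=CC2)O1 | intermediate
16 | (2E)‑N‑[(2S)‑4‑(1‑hydroxycyclopent‑3‑en‑1‑yl)‑1,1‑dimethoxy‑4‑oxobutan‑2‑yl]dec‑2‑enamide | CCCCCCC/C=C/C(=O)N[C@@H](CC(=O)C1(O)CC=CC1)C(OC)OC | intermediate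
17 | (2E)‑N‑[(2S)‑3‑[(1R)‑1‑hydroxy‑2‑oxocyclohex‑4‑en‑1‑yl]‑1,1‑dimethoxypropan‑2‑yl]dec‑2‑enamide | CCCCCCC/C=C/C(=O)N[C@@H](C[C@@]1(O)C(=O)CC=CC1)C(OC)OC | intermediate
18 | (2E)‑N‑[(2S)‑1‑[(1R)‑1‑hydroxy‑2‑oxocyclohex‑4‑en‑1‑yl]‑3‑oxopropan‑2‑yl]dec‑2‑enamide | CCCCCCC/C=C/C(=O)N[C@@H](C[C@@]1(O)C(=O)CC=CC1)C=O | intermediate
19 | (2E)‑N‑[(3S,5R)‑2‑hydroxy‑6‑oxo‑1‑oxaspiro[4.5]dec‑8‑en‑3‑yl]dec‑2‑enamide (both anomers) | CCCCCCC/C=C/C(=O)N[C@H]1C[C@@]2(OC1O)C(=O)CC=CC2 | intermediate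
20 | (2E)‑N‑[(1R,3S,4R,5R)‑1,4‑dihydroxy‑9‑oxobicyclo[3.3.1]non‑6‑en‑3‑yl]dec‑2‑enamide | CCCCCCC/C=C/C(=O)N[C@H]1C[C@@]2(O)C(=O)[C@H](C=CC2)[C@H]1O | intermediate
21 | (2E)‑N‑[(1S,3S,4R,5S,6R)‑6‑hydroperoxy‑1,4‑dihydroxy‑9‑oxobicyclo[3.3.1]non‑7‑en‑3‑yl]dec‑2‑enamide | CCCCCCC/C=C/C(=O)N[C@H]1C[C@@]2(O)C(=O)[C@H]([C@H](OO)C=C2)[C@H]1O | intermediate
22 | (2E)‑N‑[(1S,3S,4R,5S,6S,7S,8S)‑7,8‑epoxy‑1,4,6‑trihydroxy‑9‑oxobicyclo[3.3.1]nonan‑3‑yl]dec‑2‑enamide | CCCCCCC/C=C/C(=O)N[C@H]1C[C@@]2(O)C(=O)[C@H]([C@H](O)[C@@H]3O[C@@H]32)[C@H]1O | target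

**Totals**
Total step count: 9. Longest linear sequence: 8 (Steps 2–9, from 6 and 7 to 22).

**Three steps most likely to fail**

Step 7 (the proposed new step). The risks are poor selection between the two ring CH2 groups and inhibition of the Cu catalyst by the amide or acetal. The fallback uses known chemistry, sets out from 16 and comes back at 17. Catalyst control is given up and the classical stoichiometric aluminium‑alkoxide α‑ketol ring expansion is run (Al(Ot‑Bu)3, toluene, 80 °C). This gives 17 together with its epimer at the carbinol carbon, (2E)‑N‑[(2S)‑3‑[(1S)‑1‑hydroxy‑2‑oxocyclohex‑4‑en‑1‑yl]‑1,1‑dimethoxypropan‑2‑yl]dec‑2‑enamide F1. The two are separated by chromatography, and F1 is re‑equilibrated with 17 by a further pass through the same reversible ketol shift. The stereocentre then comes from separation and recycling instead of induction.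

Step 8. The risks are attack through the γ‑carbon of the dienolate, epimerisation next to the free aldehyde, and closure through an open transition state to the wrong C‑4 alcohol. The fallback sets out from 17 and comes back at 20. If the aldol gives mainly the C‑4 epimer, (2E)‑N‑[(1R,3S,4S,5R)‑1,4‑dihydroxy‑9‑oxobicyclo[3.3.1]non‑6‑en‑3‑yl]dec‑2‑enamide F2 (hydroxyl endo, trans to the amide), it is inverted rather than discarded. Mitsunobu reaction (PPh3, DIAD, 4‑nitrobenzoic acid, THF, 0 °C) brings the carboxylate in from the open exo face and gives (1R,3S,4R,5R)‑3‑[(2E)‑dec‑2‑enamido]‑1‑hydroxy‑9‑oxobicyclo[3.3.1]non‑6‑en‑4‑yl 4‑nitrobenzoate F3. Methanolysis (K2CO3, MeOH, 0 °C) then gives 20.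

Step 9. The risk is slow ene reaction of the cis‑disubstituted ring alkene with singlet oxygen, or loss of material with Ti(IV). The fallback sets out from 20 and comes back at 22, building the oxygen pattern stepwise. mCPBA/NaHCO3 (CH2Cl2, 0 °C) epoxidises the C‑6/C‑7 alkene from the exo face to the 6,7‑exo‑epoxide of 20, (2E)‑N‑[6,7‑exo‑epoxy‑1,4‑dihydroxy‑9‑oxobicyclo[3.3.1]nonan‑3‑yl]dec‑2‑enamide (other centres as in 20) F4. Et2Al–TMP (toluene, 0 °C) isomerises the epoxide to the allylic alcohol by removing H‑8, the only β‑hydrogen not at a bridgehead, giving (2E)‑N‑[(1S,3S,4R,5R,6R)‑1,4,6‑trihydroxy‑9‑oxobicyclo[3.3.1]non‑7‑en‑3‑yl]dec‑2‑enamide F5. Hydroxyl‑directed epoxidation (VO(acac)2, t‑BuOOH, CH2Cl2, 0 °C) then gives 22.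

**Further compounds**
F1 | step 7 | (2E)‑N‑[(2S)‑3‑[(1S)‑1‑hydroxy‑2‑oxocyclohex‑4‑en‑1‑yl]‑1,1‑dimethoxypropan‑2‑yl]dec‑2‑enamide | CCCCCCC/C=C/C(=O)N[C@@H](C[C@]1(O)C(=O)CC=CC1)C(OC)OC
F2 | step 8 | (2E)‑N‑[(1R,3S,4S,5R)‑1,4‑dihydroxy‑9‑oxobicyclo[3.3.1]non‑6‑en‑3‑yl]dec‑2‑enamide | CCCCCCC/C=C/C(=O)N[C@H]1C[C@@]2(O)C(=O)[C@H](C=CC2)[C@@H]1O
F3 | step 8 | (1R,3S,4R,5R)‑3‑[(2E)‑dec‑2‑enamido]‑1‑hydroxy‑9‑oxobicyclo[3.3.1]non‑6‑en‑4‑yl 4‑nitrobenzoate | CCCCCCC/C=C/C(=O)N[C@H]1C[C@@]2(O)C(=O)[C@H](C=CC2)[C@H]1OC(=O)c1ccc(cc1)[N+](=O)[O-]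
F4 | step 9 | (2E)‑N‑[6,7‑exo‑epoxy‑1,4‑dihydroxy‑9‑oxobicyclo[3.3.1]nonan‑3‑yl]dec‑2‑enamide (other centres as in 20) | CCCCCCC/C=C/C(=O)N[C@H]1C[C@@]2(O)C(=O)[C@H]([C@@H]3O[C@@H]3C2)[C@H]1O
F5 | step 9 | (2E)‑N‑[(1S,3S,4R,5R,6R)‑1,4,6‑trihydroxy‑9‑oxobicyclo[3.3.1]non‑7‑en‑3‑yl]dec‑2‑enamide | CCCCCCC/C=C/C(=O)N[C@H]1C[C@@]2(O)C(=O)[C@H]([C@H](O)C=C2)[C@H]1O
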